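## Retrosynthetic overview

1. Target ⇐ face-selective epoxidation of the 4E alkene of a macrocyclic dienolide (last step; ring C, the epoxide).
2. Butenolide (ring B) ⇐ ring-closing metathesis of a C6 2-(acetoxymethyl)acrylate onto a C7 methylidene, which brings in C11–C13.
3. Ten-membered carbocycle (ring A) ⇐ C6–C7 bond by an electrochemical Ni/Cr alkenyl iodide–aldehyde macrocyclisation of an acyclic iodo-enal (key step; C6 set by C8).
4. Seco chain ⇐ C1–C2 bond from a C2–C6 Grignard reagent (Negishi carboalumination of 4-bromobut-1-yne) and a lactone carbonyl; the freed C8–OH is esterified with angelic acid.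
5. Lactone ⇐ (5S)-5-(hydroxymethyl)oxolan-2-one from the L-glutamic acid pool (C8 bought; trans-methylation sets C10; CH2OH → alkyne → 2-iodoalkene). Rings form in the order A, B, C.

Assumption: atom labels C1–C13 follow the germacrane numbering of the target (C1 ketone, C4 and C10 methyl-bearing, C6 lactone O, C7=C11 butenolide alkene, C8 angelate, C12 lactone C=O, C13 acetoxymethyl). Ring locants of 21, 22 and 26 use the same numbers; in the undecadienes 15 and 18–20, chain C2, C3, C5, C6, C9 and C11 are C7, C8, C10, C1, C4 and C6.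

## Route

Step 1
Reactants: 1 (5S)-5-(hydroxymethyl)oxolan-2-one
Product: 2 (5S)-5-({[tert-butyl(diphenyl)silyl]oxy}methyl)oxolan-2-one
Conditions: TBDPSCl, imidazole, DMF, 0 °C to rt
Reagents that add atoms: tert-butyl(chloro)diphenylsilane, CC(C)(C)[Si](Cl)(c1ccccc1)c1ccccc1
Why: Silylation of the primary alcohol installs a bulky C5 substituent that will steer the enolate alkylation, and no stereocentre is touched.

Step 2
Reactants: 2
Product: 4 (3R,5S)-5-({[tert-butyl(diphenyl)silyl]oxy}methyl)-3-methyloxolan-2-one, via lithium enolate 3 (not isolated)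
Conditions: LiN(iPr)2, THF, −78 °C; MeI, −78 to −40 °C
Reagents that add atoms: iodomethane, CI
Why: Lactone enolate alkylation in which MeI attacks the face anti to the C5 silyloxymethyl group, so the bought centre (C8) sets C10 as the 3,5-trans (3R) isomer.

Step 3
Reactants: 4
Product: 5 (3R,5S)-5-(hydroxymethyl)-3-methyloxolan-2-one
Conditions: Bu4NF, AcOH, THF, 0 °C to rt
Reagents that add atoms: none
Why: Acetic-acid-buffered fluoride desilylation frees the primary alcohol without translactonisation or epimerisation.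

Step 4
Reactants: 5
Product: 7 (3R,5S)-5-ethynyl-3-methyloxolan-2-one, via lactone aldehyde 6 (not isolated)
Conditions: (COCl)2, DMSO, CH2Cl2, −78 °C, then Et3N; crude aldehyde, dimethyl (1-diazo-2-oxopropyl)phosphonate, K2CO3, MeOH, 0 °C; dilute acid work-up
Reagents that add atoms: dimethyl (1-diazo-2-oxopropyl)phosphonate, CC(=O)C(=[N+]=[N-])P(=O)(OC)OC
Why: Swern oxidation followed by Seyferth–Gilbert homologation (Ohira–Bestmann reagent) converts CH2OH into the terminal alkyne at 0 °C, cold enough to hold the α-oxygenated centre C8, and the acidic work-up recloses any methanolysed lactone.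

Step 5
Reactants: 7
Product: 8 (3R,5S)-5-(1-iodoethenyl)-3-methyloxolan-2-one
Conditions: NaI, Me3SiCl, H2O, MeCN, rt
Reagents that add atoms: sodium iodide, [Na+].[I-]
Why: Markovnikov hydroiodination of the terminal alkyne by HI made in the flask gives the 2-iodo-1-alkene, as it does with propargylic alcohols, and leaves both stereocentres alone.

Step 6
Reactants: 9 4-bromobut-1-yne
Product: 11 ethyl (2E)-5-bromo-3-methylpent-2-enoate, via alkenylalane 10 (not isolated)
Conditions: AlMe3, Cp2ZrCl2 (25 mol%), CH2Cl2, 0 °C to rt; ClCO2Et, 0 °C to rt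
Reagents that add atoms: trimethylaluminium, C[Al](C)C; ethyl chloroformate, CCOC(=O)Cl
Why: Zirconium-catalysed Negishi carboalumination adds methyl and aluminium syn across the alkyne and the alkenylalane is acylated with retention, which fixes the E trisubstituted C4=C5 alkene.

Step 7
Reactants: 11
Product: 12 (2E)-5-bromo-3-methylpent-2-en-1-ol
Conditions: iBu2AlH, CH2Cl2, −78 °C; aq. potassium sodium tartrate
Reagents that add atoms: none
Why: 1,2-Reduction of the enoate by iBu2AlH leaves the primary bromide and the alkene geometry untouched.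

Step 8
Reactants: 12
Product: 13 {[(2E)-5-bromo-3-methylpent-2-en-1-yl]oxy}triethylsilane
Conditions: Et3SiCl, imidazole, CH2Cl2, 0 °C
Reagents that add atoms: chlorotriethylsilane, CC[Si](Cl)(CC)CC
Why: Silyl protection of the C6 hydroxyl allows the Grignard reagent to be made, and a primary triethylsilyl ether can later be removed under very mild acid.

Step 9
Reactants: 13 {[(2E)-5-bromo-3-methylpent-2-en-1-yl]oxy}triethylsilane; 8 (3R,5S)-5-(1-iodoethenyl)-3-methyloxolan-2-one
Product: 15 (3S,5R,9E)-3-hydroxy-2-iodo-5,9-dimethyl-11-[(triethylsilyl)oxy]undeca-1,9-dien-6-one, via Grignard reagent 14 (not isolated)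
Conditions: Mg, THF, rt; then 8, THF, −78 °C; aq. NH4Cl at −78 °C
Reagents that add atoms: none
Why: Acyl substitution stopped at the ketone stage, because at −78 °C the primary Grignard reagent adds once to the γ-lactone and the magnesium hemiketal survives until the cold quench; this forms C1–C2, alkyl Grignard reagents do not exchange with the alkenyl iodide, and C8 and C10 are carried over unchanged.

Step 10
Reactants: 15 (3S,5R,9E)-3-hydroxy-2-iodo-5,9-dimethyl-11-[(triethylsilyl)oxy]undeca-1,9-dien-6-one; 16 angelic acid, (2Z)-2-methylbut-2-enoic acid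
Product: 18 (3S,5R,9E)-2-iodo-5,9-dimethyl-6-oxo-11-[(triethylsilyl)oxy]undeca-1,9-dien-3-yl (2Z)-2-methylbut-2-enoate, via mixed anhydride 17 (not isolated)
Conditions: 2,4,6-Cl3C6H2COCl, Et3N, PhMe, rt; then 15, 60 °C
Reagents that add atoms: none
Why: Yamaguchi-type esterification through the 2,4,6-trichlorobenzoyl mixed anhydride without DMAP acylates the open-chain C8 hydroxyl with retention and avoids Z to E isomerisation of the angelate.

Step 11
Reactants: 18
Product: 19 (3S,5R,9E)-11-hydroxy-2-iodo-6,6-dimethoxy-5,9-dimethylundeca-1,9-dien-3-yl (2Z)-2-methylbut-2-enoate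
Conditions: HC(OMe)3, MeOH, PPTS (5 mol%), rt
Reagents that add atoms: trimethyl orthoformate, COC(OC)OC; methanol, CO
Why: Acid-catalysed ketalisation masks the C1 ketone, which would otherwise be attacked by the C7 alkenylmetal in a five-membered ring closure, and the same acidic methanol cleaves the primary triethylsilyl ether.

Step 12
Reactants: 19
Product: 20 (3S,5R,9E)-2-iodo-6,6-dimethoxy-5,9-dimethyl-11-oxoundeca-1,9-dien-3-yl (2Z)-2-methylbut-2-enoate
Conditions: MnO2, CH2Cl2, rt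
Reagents that add atoms: none
Why: MnO2 oxidises only the allylic alcohol, giving the E enal without touching the ketal, the ester or the alkenyl iodide.

Step 13
Reactants: 20
Product: 22 (4E,6R,8S,10R)-6-hydroxy-4,10-dimethyl-7-methylidene-1-oxocyclodec-4-en-8-yl (2Z)-2-methylbut-2-enoate, via macrocyclic ketal 21 (not isolated)
Conditions: CrCl2 (20 mol%), NiCl2(dme) (5 mol%), Cp2ZrCl2 (1.5 equiv), LiCl, Bu4NPF6, DMF, Al anode, Ni-foam cathode, constant current (2.5 F/mol), 20 added by syringe pump to 2 mM, rt; aqueous work-up; then PPTS, acetone/H2O, rt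
Reagents that add atoms: none
Why: Proposed new method: an electrocatalytic Nozaki–Hiyama–Kishi macrocyclisation in which zerovalent nickel inserts into the C–I bond, the alkenyl group passes to trivalent chromium and adds 1,2 to the enal to form C6–C7 and ring A, Cp2ZrCl2 frees chromium from the alkoxide and the cathode returns it to the divalent state; the closest known reactions are the intermolecular electrochemical Nozaki–Hiyama–Kishi coupling and stoichiometric CrCl2/NiCl2 macrocyclisations, and an electrochemical medium-ring closure has not been shown; C6 is set by the bought C8 because allylic 1,3-strain makes H6 and H8 eclipse the methylidene, which places O6 cis to O8 (6R in 22, the 6S centre of the target).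

Step 14
Reactants: 23 2-(bromomethyl)prop-2-enoic acid
Product: 24 2-(acetoxymethyl)prop-2-enoic acid
Conditions: KOAc (5 equiv), AcOH, 60 °C
Reagents that add atoms: potassium acetate, CC(=O)[O-].[K+]
Why: Nucleophilic displacement of the activated allylic bromide by excess acetate, which outcompetes the substrate's own carboxylate.

Step 15
Reactants: 22 (4E,6R,8S,10R)-6-hydroxy-4,10-dimethyl-7-methylidene-1-oxocyclodec-4-en-8-yl (2Z)-2-methylbut-2-enoate; 24 2-(acetoxymethyl)prop-2-enoic acid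
Product: 26 (4E,6R,8S,10R)-6-{[2-(acetoxymethyl)prop-2-enoyl]oxy}-4,10-dimethyl-7-methylidene-1-oxocyclodec-4-en-8-yl (2Z)-2-methylbut-2-enoate, via acid chloride 25 (not isolated)
Conditions: (COCl)2, DMF (cat.), CH2Cl2, 0 °C; then 22, pyridine, CH2Cl2, −20 to 0 °C
Reagents that add atoms: none
Why: Acylation of the C6 alcohol by the acid chloride with pyridine, chosen over DMAP to avoid allylic (SN2') displacement of the acetate, brings in C11, C12 and C13 with the acetate already in place.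

Step 16
Reactants: 26
Product: 27 (4E,6R,8S,10R)-13-acetoxy-8-[(2Z)-2-methylbut-2-enoyloxy]-1-oxogermacra-4,7(11)-dien-12,6-olide
Conditions: second-generation Hoveyda–Grubbs catalyst (15 mol%), 1,4-benzoquinone (30 mol%), PhMe (2 mM), 100 °C, argon sparge
Reagents that add atoms: none
Why: Ring-closing metathesis between the two 1,1-disubstituted alkenes expels ethene and forms the five-membered butenolide with its tetrasubstituted C7=C11 alkene, a closure known for simple 3,4-disubstituted furanones; benzoquinone suppresses hydride-mediated isomerisation.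

Step 17
Reactants: 27
Product: 28 (4R,5R,6S,8S,10R)-13-acetoxy-8-[(2Z)-2-methylbut-2-enoyloxy]-4,5-epoxy-1-oxogermacr-7(11)-en-12,6-olide (the target)
Conditions: mCPBA (1.1 equiv), NaHCO3, CH2Cl2, 0 °C
Reagents that add atoms: 3-chloroperoxybenzoic acid, OOC(=O)c1cccc(Cl)c1
Why: Prilezhaev epoxidation of the only electron-rich alkene; allylic 1,3-strain between the C4 methyl and C6 holds H6 in the alkene plane, so the peracid attacks the peripheral face syn to the lactone oxygen and away from the ring chain at C7, giving the trans (4R,5R) epoxide under control of C6.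

## Compound list

1 | (5S)-5-(hydroxymethyl)oxolan-2-one | O=C1CC[C@@H](CO)O1 | starting material
2 | (5S)-5-({[tert-butyl(diphenyl)silyl]oxy}methyl)oxolan-2-one | O=C1CC[C@@H](CO[Si](c2ccccc2)(c2ccccc2)C(C)(C)C)O1 | intermediate
3 | lithium enolate of 2 | [Li]OC1=CC[C@@H](CO[Si](c2ccccc2)(c2ccccc2)C(C)(C)C)O1 | intermediate
4 | (3R,5S)-5-({[tert-butyl(diphenyl)silyl]oxy}methyl)-3-methyloxolan-2-one | C[C@@H]1C[C@@H](CO[Si](c2ccccc2)(c2ccccc2)C(C)(C)C)OC1=O | intermediate
5 | (3R,5S)-5-(hydroxymethyl)-3-methyloxolan-2-one | C[C@@H]1C[C@@H](CO)OC1=O | intermediate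
6 | (2S,4R)-4-methyl-5-oxooxolane-2-carbaldehyde | C[C@@H]1C[C@@H](C=O)OC1=O | intermediate
7 | (3R,5S)-5-ethynyl-3-methyloxolan-2-one | C[C@@H]1C[C@@H](C#C)OC1=O | intermediate
8 | (3R,5S)-5-(1-iodoethenyl)-3-methyloxolan-2-one | C[C@@H]1C[C@@H](C(I)=C)OC1=O | intermediate
9 | 4-bromobut-1-yne | BrCCC#C | starting material
10 | [(1E)-4-bromo-2-methylbut-1-en-1-yl]dimethylalane | BrCC/C(C)=C/[Al](C)C | intermediate
11 | ethyl (2E)-5-bromo-3-methylpent-2-enoate | BrCC/C(C)=C/C(=O)OCC | intermediate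
12 | (2E)-5-bromo-3-methylpent-2-en-1-ol | BrCC/C(C)=C/CO | intermediate
13 | {[(2E)-5-bromo-3-methylpent-2-en-1-yl]oxy}triethylsilane | BrCC/C(C)=C/CO[Si](CC)(CC)CC | intermediate
14 | {(3E)-3-methyl-5-[(triethylsilyl)oxy]pent-3-en-1-yl}magnesium bromide | Br[Mg]CC/C(C)=C/CO[Si](CC)(CC)CC | intermediate
15 | (3S,5R,9E)-3-hydroxy-2-iodo-5,9-dimethyl-11-[(triethylsilyl)oxy]undeca-1,9-dien-6-one | O[C@H](C(I)=C)C[C@@H](C)C(=O)CC/C(C)=C/CO[Si](CC)(CC)CC | intermediate
16 | angelic acid, (2Z)-2-methylbut-2-enoic acid | C/C=C(/C)C(=O)O | starting material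
17 | (2Z)-2-methylbut-2-enoic 2,4,6-trichlorobenzoic anhydride | C/C=C(/C)C(=O)OC(=O)c1c(Cl)cc(Cl)cc1Cl | intermediate
18 | (3S,5R,9E)-2-iodo-5,9-dimethyl-6-oxo-11-[(triethylsilyl)oxy]undeca-1,9-dien-3-yl (2Z)-2-methylbut-2-enoate | C/C=C(/C)C(=O)O[C@H](C(I)=C)C[C@@H](C)C(=O)CC/C(C)=C/CO[Si](CC)(CC)CC | intermediate
19 | (3S,5R,9E)-11-hydroxy-2-iodo-6,6-dimethoxy-5,9-dimethylundeca-1,9-dien-3-yl (2Z)-2-methylbut-2-enoate | C/C=C(/C)C(=O)O[C@H](C(I)=C)C[C@@H](C)C(OC)(OC)CC/C(C)=C/CO | intermediate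
20 | (3S,5R,9E)-2-iodo-6,6-dimethoxy-5,9-dimethyl-11-oxoundeca-1,9-dien-3-yl (2Z)-2-methylbut-2-enoate | C/C=C(/C)C(=O)O[C@H](C(I)=C)C[C@@H](C)C(OC)(OC)CC/C(C)=C/C=O | intermediate
21 | (4E,6R,8S,10R)-6-hydroxy-1,1-dimethoxy-4,10-dimethyl-7-methylidenecyclodec-4-en-8-yl (2Z)-2-methylbut-2-enoate | C/C=C(/C)C(=O)O[C@H]1C[C@@H](C)C(OC)(OC)CC/C(C)=C/[C@@H](O)C1=C | intermediate
22 | (4E,6R,8S,10R)-6-hydroxy-4,10-dimethyl-7-methylidene-1-oxocyclodec-4-en-8-yl (2Z)-2-methylbut-2-enoate | C/C=C(/C)C(=O)O[C@H]1C[C@@H](C)C(=O)CC/C(C)=C/[C@@H](O)C1=C | intermediate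
23 | 2-(bromomethyl)prop-2-enoic acid | C=C(CBr)C(=O)O | starting material
24 | 2-(acetoxymethyl)prop-2-enoic acid | CC(=O)OCC(=C)C(=O)O | intermediate
25 | 2-(acetoxymethyl)prop-2-enoyl chloride | CC(=O)OCC(=C)C(Cl)=O | intermediate
26 | (4E,6R,8S,10R)-6-{[2-(acetoxymethyl)prop-2-enoyl]oxy}-4,10-dimethyl-7-methylidene-1-oxocyclodec-4-en-8-yl (2Z)-2-methylbut-2-enoate | C/C=C(/C)C(=O)O[C@H]1C[C@@H](C)C(=O)CC/C(C)=C/[C@@H](OC(=O)C(=C)COC(C)=O)C1=C | intermediate
27 | (4E,6R,8S,10R)-13-acetoxy-8-[(2Z)-2-methylbut-2-enoyloxy]-1-oxogermacra-4,7(11)-dien-12,6-olide | C/C=C(/C)C(=O)O[C@H]1C[C@@H](C)C(=O)CC/C(C)=C/[C@H]2OC(=O)C(COC(C)=O)=C12 | intermediate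
28 | (4R,5R,6S,8S,10R)-13-acetoxy-8-[(2Z)-2-methylbut-2-enoyloxy]-4,5-epoxy-1-oxogermacr-7(11)-en-12,6-olide | C/C=C(/C)C(=O)O[C@H]1C[C@@H](C)C(=O)CC[C@@]2(C)O[C@@H]2[C@H]2OC(=O)C(COC(C)=O)=C12 | target

## Step count and risks

Total: 17 steps. Longest linear sequence: 13 steps (1–5, 9–13, 15–17).

**Step 13 (electrochemical macrocyclisation, the proposed new step).** The hazards are oligomerisation at 2 mM, slow chromium turnover, and β-elimination of the C8 angelate from the C7 alkenylmetal to an allene. The fallback uses known chemistry, a nickel-catalysed reductive alkyne–aldehyde macrocyclisation with a bulky carbene ligand, which closes at the internal alkyne carbon and never places a metal on C7 next to the ester. It sets out from 7 and comes back at 22. Lactone 7 is opened at −78 °C with 2.2 equiv of 14 (the first equivalent is consumed by the acetylenic proton) to give (3S,5R,9E)-3-hydroxy-5,9-dimethyl-11-[(triethylsilyl)oxy]undec-9-en-1-yn-6-one F1. Esterification with 16 as in step 10 gives the angelate (3S,5R,9E)-5,9-dimethyl-6-oxo-11-[(triethylsilyl)oxy]undec-9-en-1-yn-3-yl (2Z)-2-methylbut-2-enoate F2. Swern oxidation, which cleaves and oxidises the primary triethylsilyl ether in one operation, gives the ynal (3S,5R,9E)-5,9-dimethyl-6,11-dioxoundec-9-en-1-yn-3-yl (2Z)-2-methylbut-2-enoate F3. Slow addition of F3 to Ni(cod)2, 1,3-bis(2,6-diisopropylphenyl)imidazol-2-ylidene and Et3SiH in THF, an aldehyde-selective coupling, closes ring A to (4E,6R,8S,10R)-4,10-dimethyl-7-methylidene-1-oxo-6-[(triethylsilyl)oxy]cyclodec-4-en-8-yl (2Z)-2-methylbut-2-enoate F4. HF·pyridine then gives 22.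

**Step 16 (ring-closing metathesis to a tetrasubstituted butenolide on a hindered macrocycle).** The fallback forms C7=C11 by carbonyl olefination instead. It sets out from 22 and comes back at 28.
- Hydroxyl-directed mCPBA epoxidation of 22 gives (4R,5R,6S,8S,10R)-4,5-epoxy-6-hydroxy-4,10-dimethyl-7-methylidene-1-oxocyclodecan-8-yl (2Z)-2-methylbut-2-enoate F5, which also removes the competing electron-rich alkene.
- DCC coupling with 3-[(tert-butyldimethylsilyl)oxy]-2-(diethoxyphosphoryl)propanoic acid gives (4R,5R,6S,8S,10R)-6-({3-[(tert-butyldimethylsilyl)oxy]-2-(diethoxyphosphoryl)propanoyl}oxy)-4,5-epoxy-4,10-dimethyl-7-methylidene-1-oxocyclodecan-8-yl (2Z)-2-methylbut-2-enoate F6.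
- OsO4/N-methylmorpholine N-oxide and then NaIO4 cleave the methylidene to the ketone (4R,5R,6R,8S,10R)-6-({3-[(tert-butyldimethylsilyl)oxy]-2-(diethoxyphosphoryl)propanoyl}oxy)-4,5-epoxy-4,10-dimethyl-1,7-dioxocyclodecan-8-yl (2Z)-2-methylbut-2-enoate F7.
- Intramolecular Horner–Wadsworth–Emmons reaction (LiCl, iPr2NEt, MeCN) gives (4R,5R,6S,8S,10R)-13-[(tert-butyldimethylsilyl)oxy]-8-[(2Z)-2-methylbut-2-enoyloxy]-4,5-epoxy-1-oxogermacr-7(11)-en-12,6-olide F8.
- HF·pyridine gives (4R,5R,6S,8S,10R)-13-hydroxy-8-[(2Z)-2-methylbut-2-enoyloxy]-4,5-epoxy-1-oxogermacr-7(11)-en-12,6-olide F9, and Ac2O/pyridine gives 28.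

**Step 9 (single Grignard addition to the lactone; the risk is double addition to a diol).** The fallback uses a Weinreb amide as the acyl electrophile. It sets out from 8 and comes back at 18. Me(MeO)NH·HCl and AlMe3 in CH2Cl2 open 8 to (2R,4S)-4-hydroxy-5-iodo-N-methoxy-N,2-dimethylhex-5-enamide F10. Esterification with 16 as in step 10 gives (3S,5R)-2-iodo-6-[methoxy(methyl)amino]-5-methyl-6-oxohex-1-en-3-yl (2Z)-2-methylbut-2-enoate F11. Addition of 14 at −40 °C, where the chelated amide adduct forms faster than the hindered angelate reacts, gives 18 directly.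

## Further compounds

F1 | step 13 | (3S,5R,9E)-3-hydroxy-5,9-dimethyl-11-[(triethylsilyl)oxy]undec-9-en-1-yn-6-one | O[C@H](C#C)C[C@@H](C)C(=O)CC/C(C)=C/CO[Si](CC)(CC)CC
F2 | step 13 | (3S,5R,9E)-5,9-dimethyl-6-oxo-11-[(triethylsilyl)oxy]undec-9-en-1-yn-3-yl (2Z)-2-methylbut-2-enoate | C/C=C(/C)C(=O)O[C@H](C#C)C[C@@H](C)C(=O)CC/C(C)=C/CO[Si](CC)(CC)CC
F3 | step 13 | (3S,5R,9E)-5,9-dimethyl-6,11-dioxoundec-9-en-1-yn-3-yl (2Z)-2-methylbut-2-enoate | C/C=C(/C)C(=O)O[C@H](C#C)C[C@@H](C)C(=O)CC/C(C)=C/C=O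
F4 | step 13 | (4E,6R,8S,10R)-4,10-dimethyl-7-methylidene-1-oxo-6-[(triethylsilyl)oxy]cyclodec-4-en-8-yl (2Z)-2-methylbut-2-enoate | C/C=C(/C)C(=O)O[C@H]1C[C@@H](C)C(=O)CC/C(C)=C/[C@@H](O[Si](CC)(CC)CC)C1=C
F5 | step 16 | (4R,5R,6S,8S,10R)-4,5-epoxy-6-hydroxy-4,10-dimethyl-7-methylidene-1-oxocyclodecan-8-yl (2Z)-2-methylbut-2-enoate | C/C=C(/C)C(=O)O[C@H]1C[C@@H](C)C(=O)CC[C@@]2(C)O[C@@H]2[C@@H](O)C1=C
F6 | step 16 | (4R,5R,6S,8S,10R)-6-({3-[(tert-butyldimethylsilyl)oxy]-2-(diethoxyphosphoryl)propanoyl}oxy)-4,5-epoxy-4,10-dimethyl-7-methylidene-1-oxocyclodecan-8-yl (2Z)-2-methylbut-2-enoate | C/C=C(/C)C(=O)O[C@H]1C[C@@H](C)C(=O)CC[C@@]2(C)O[C@@H]2[C@@H](OC(=O)C(CO[Si](C)(C)C(C)(C)C)P(=O)(OCC)OCC)C1=C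
F7 | step 16 | (4R,5R,6R,8S,10R)-6-({3-[(tert-butyldimethylsilyl)oxy]-2-(diethoxyphosphoryl)propanoyl}oxy)-4,5-epoxy-4,10-dimethyl-1,7-dioxocyclodecan-8-yl (2Z)-2-methylbut-2-enoate | C/C=C(/C)C(=O)O[C@H]1C[C@@H](C)C(=O)CC[C@@]2(C)O[C@@H]2[C@@H](OC(=O)C(CO[Si](C)(C)C(C)(C)C)P(=O)(OCC)OCC)C1=O
F8 | step 16 | (4R,5R,6S,8S,10R)-13-[(tert-butyldimethylsilyl)oxy]-8-[(2Z)-2-methylbut-2-enoyloxy]-4,5-epoxy-1-oxogermacr-7(11)-en-12,6-olide | C/C=C(/C)C(=O)O[C@H]1C[C@@H](C)C(=O)CC[C@@]2(C)O[C@@H]2[C@H]2OC(=O)C(CO[Si](C)(C)C(C)(C)C)=C12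
F9 | step 16 | (4R,5R,6S,8S,10R)-13-hydroxy-8-[(2Z)-2-methylbut-2-enoyloxy]-4,5-epoxy-1-oxogermacr-7(11)-en-12,6-olide | C/C=C(/C)C(=O)O[C@H]1C[C@@H](C)C(=O)CC[C@@]2(C)O[C@@H]2[C@H]2OC(=O)C(CO)=C12
F10 | step 9 | (2R,4S)-4-hydroxy-5-iodo-N-methoxy-N,2-dimethylhex-5-enamide | O[C@H](C(I)=C)C[C@@H](C)C(=O)N(C)OC
F11 | step 9 | (3S,5R)-2-iodo-6-[methoxy(methyl)amino]-5-methyl-6-oxohex-1-en-3-yl (2Z)-2-methylbut-2-enoate | C/C=C(/C)C(=O)O[C@H](C(I)=C)C[C@@H](C)C(=O)N(C)OC
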